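**Strategy.** The route rests on cutting the C4–C5 bond of the decenoate chain, where the primary allylic carbon C5 of the 6Z-trisubstituted alkene (C6=C7) meets the CH2 (C4) next to the C3 methyl stereocentre. C3, flanked by two CH2 groups, is read as a desymmetrised 3-methylglutarate: one carboxyl of the commercial (R)-half-ester is excised as CO2 to give a C4 iodide, then an ester-tolerant alkylzinc. In the key step this zinc reagent is joined to a neryl-type Z-allylic chloride carrying the 2,4-disubstituted furan and its 3-furylmethyl arm by cobalt-catalysed SN2 allylation. This gives the target directly, with alkene geometry and stereocentre intact; both furan rings and the ester are spectators.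

Key step: step 8

Assumption: the chain is numbered C1 (ester carbon) to C10 (CH2 on the furan), and (R)-methyl hydrogen 3-methylglutarate 15 is bought as the single enantiomer; the C3 descriptor changes from R (15) to S (17, 18) and back to R (19) only through CIP priorities, the spatial arrangement being the same throughout.

**Step 1**
Reactants: 1 3-bromofuran; 2 4-bromofuran-2-carbaldehyde
Product: 4 (4-bromofuran-2-yl)(furan-3-yl)methanol (racemic), via furan-3-yllithium 3 (not isolated)
Conditions: 1 (1.05 equiv), n-BuLi (1.0 equiv), Et2O, −78 °C; then 2 in THF, −78 °C; H2O quench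
Reagents that add atoms: none
Why: Br/Li exchange at −78 °C gives furan-3-yllithium, which stays at C3 at this temperature and adds 1,2 to the aldehyde of 2 much faster than it exchanges with the ring bromide (organolithium carbonyl addition); the carbinol centre forms racemic and is erased in step 2.

**Step 2**
Reactants: 4 (4-bromofuran-2-yl)(furan-3-yl)methanol
Product: 5 4-bromo-2-(furan-3-ylmethyl)furan
Conditions: Et3SiH (3 equiv), CF3CO2H (2 equiv), CH2Cl2, −20 → 0 °C, carbinol added slowly to the silane/acid mixture
Reagents that add atoms: none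
Why: Ionic hydrogenation: TFA ionises the doubly furyl-stabilised carbinol and the excess Et3SiH should trap the cation by hydride transfer before it can alkylate a furan ring, while the ring C–Br bond is inert.

**Step 3**
Reactants: 5 4-bromo-2-(furan-3-ylmethyl)furan; 6 allylboronic acid pinacol ester
Product: 7 4-allyl-2-(furan-3-ylmethyl)furan
Conditions: PdCl2(dppf)·CH2Cl2 (5 mol%), CsF (3 equiv), THF, 65 °C
Reagents that add atoms: none
Why: Suzuki–Miyaura coupling with fluoride-activated allyl-Bpin replaces the C4 bromide by allyl; the parent allyl group has no α/γ ambiguity and the weak base should leave the terminal alkene unconjugated.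

**Step 4**
Reactants: 8 but-2-yn-1-ol
Product: 10 (Z)-3-iodobut-2-en-1-ol, via cyclic alkenylalanate 9 (not isolated)
Conditions: Red-Al (1.6 equiv), Et2O, 0 °C → rt; EtOAc; then I2 (1.5 equiv), THF, −78 → 0 °C; aq. Rochelle salt/Na2S2O3
Reagents that add atoms: iodine, II
Why: Hydroxyl-directed trans-hydroalumination of the propargylic alcohol delivers hydride to C2 and aluminium to C3 inside a five-membered alanate, and iodinolysis of the C–Al bond with retention places iodine cis to CH2OH, which defines the Z geometry.

**Step 5**
Reactants: 7 4-allyl-2-(furan-3-ylmethyl)furan; 10 (Z)-3-iodobut-2-en-1-ol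
Product: 12 (Z)-6-[5-(furan-3-ylmethyl)furan-3-yl]-3-methylhex-2-en-1-ol, via B-alkyl-9-BBN adduct 11 (not isolated)
Conditions: 9-BBN-H (1.2 equiv), THF, 0 °C → rt; then 10, PdCl2(dppf)·CH2Cl2 (5 mol%), AsPh3 (10 mol%), Cs2CO3 (3 equiv), DMF/H2O, rt
Reagents that add atoms: none
Why: 9-BBN hydroborates only the terminal alkene of 7 at its CH2 end (the furans are inert), and the B-alkyl Suzuki–Miyaura coupling with vinyl iodide 10 proceeds with retention at the sp2 carbon, so the new chain sits cis to CH2OH and the 6Z alkene of the target is fixed here.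

**Step 6**
Reactants: 12 (Z)-6-[5-(furan-3-ylmethyl)furan-3-yl]-3-methylhex-2-en-1-ol
Product: 14 4-[(4Z)-6-chloro-4-methylhex-4-en-1-yl]-2-(furan-3-ylmethyl)furan, via allylic mesylate 13 (not isolated)
Conditions: MsCl (1.3 equiv), LiCl (3 equiv), s-collidine (1.5 equiv), DMF, 0 °C; used without storage
Reagents that add atoms: lithium chloride, [Li+].[Cl-]
Why: Mesylation followed in the same flask by SN2 displacement with chloride at the primary allylic carbon at 0 °C converts the alcohol into the chloride without allylic transposition or Z/E isomerisation, as is standard for nerol-type alcohols.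

**Step 7**
Reactants: 15 (R)-5-methoxy-3-methyl-5-oxopentanoic acid [(R)-methyl hydrogen 3-methylglutarate]
Product: 17 methyl (S)-4-iodo-3-methylbutanoate, via acyl hypoiodite 16 (not isolated)
Conditions: PhI(OAc)2 (1.1 equiv, two portions), I2 (1.0 equiv), cyclohexane, W lamp, reflux
Reagents that add atoms: iodine, II
Why: Hunsdiecker-type iododecarboxylation: PhI(OAc)2/I2 converts the acid into an acyl hypoiodite whose photolysis gives the acyloxy radical, loss of CO2 and iodine capture by the primary C4 radical; C3 is not involved, so its configuration is retained.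

**Step 8**
Reactants: 17 methyl (S)-4-iodo-3-methylbutanoate; 14 4-[(4Z)-6-chloro-4-methylhex-4-en-1-yl]-2-(furan-3-ylmethyl)furan
Product: 19 methyl (3R,6Z)-10-[5-(furan-3-ylmethyl)furan-3-yl]-3,7-dimethyldec-6-enoate (target), via alkylzinc iodide 18 (not isolated)
Conditions: (i) 17 (2 equiv), Zn dust (activated with BrCH2CH2Br/TMSCl), LiCl, THF, 40 °C; (ii) 14 (1 equiv), CoBr2 (10 mol%), THF/NMP, −10 °C → rt
Reagents that add atoms: none
Why: Zinc inserts into the primary C–I bond of 17 to give the ester-tolerant γ-zincio ester 18; alkyl transfer from zinc to cobalt should give a low-valent alkylcobalt species that attacks allylic chloride 14 at its unhindered CH2Cl carbon (C5) and reductively eliminates to forge C4–C5. The closest known reaction type is the cobalt-catalysed SN2-selective allylation of alkylzinc reagents with allylic chlorides, established for geranyl- and neryl-type chlorides and complementary to the SN2'-selective copper-mediated variant. No ring is closed and no stereocentre is created: C3 comes in from 15 and is not at the reacting carbon or α to the ester, so it cannot epimerise. The step needs α- over γ-regioselectivity and retention of the 6Z geometry; the γ-carbon C7 is fully substituted, so attack there would build a quaternary centre, and at −10 °C the cobalt–allyl intermediate is expected to couple faster than it can isomerise syn/anti. The methyl ester and both furan rings are inert to the organozinc under these conditions.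

**Compound list**
1 | 3-bromofuran | Brc1ccoc1 | starting material
2 | 4-bromofuran-2-carbaldehyde | O=Cc1cc(Br)co1 | starting material
3 | furan-3-yllithium | [Li]c1ccoc1 | intermediate
4 | (4-bromofuran-2-yl)(furan-3-yl)methanol (racemic) | OC(c1ccoc1)c1cc(Br)co1 | intermediate
5 | 4-bromo-2-(furan-3-ylmethyl)furan | Brc1coc(Cc2ccoc2)c1 | intermediate
6 | allylboronic acid pinacol ester (2-allyl-4,4,5,5-tetramethyl-1,3,2-dioxaborolane) | C=CCB1OC(C)(C)C(C)(C)O1 | starting material
7 | 4-allyl-2-(furan-3-ylmethyl)furan | C=CCc1coc(Cc2ccoc2)c1 | intermediate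
8 | but-2-yn-1-ol | CC#CCO | starting material
9 | sodium 2,2-bis(2-methoxyethoxy)-3-methyl-2,5-dihydro-1,2-oxaluminol-2-uide (cyclic alkenylalanate) | [Na+].CC1=CCO[Al-]1(OCCOC)OCCOC | intermediate
10 | (Z)-3-iodobut-2-en-1-ol | OC/C=C(/C)I | intermediate
11 | 9-{3-[5-(furan-3-ylmethyl)furan-3-yl]propyl}-9-borabicyclo[3.3.1]nonane | C1CC2CCCC(C1)B2CCCc1coc(Cc2ccoc2)c1 | intermediate
12 | (Z)-6-[5-(furan-3-ylmethyl)furan-3-yl]-3-methylhex-2-en-1-ol | OC/C=C(/C)CCCc1coc(Cc2ccoc2)c1 | intermediate
13 | (Z)-6-[5-(furan-3-ylmethyl)furan-3-yl]-3-methylhex-2-en-1-yl methanesulfonate | CS(=O)(=O)OC/C=C(/C)CCCc1coc(Cc2ccoc2)c1 | intermediate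
14 | 4-[(4Z)-6-chloro-4-methylhex-4-en-1-yl]-2-(furan-3-ylmethyl)furan | ClC/C=C(/C)CCCc1coc(Cc2ccoc2)c1 | intermediate
15 | (R)-5-methoxy-3-methyl-5-oxopentanoic acid | COC(=O)C[C@H](C)CC(=O)O | starting material
16 | (S)-5-methoxy-3-methyl-5-oxopentanoyl hypoiodite | COC(=O)C[C@H](C)CC(=O)OI | intermediate
17 | methyl (S)-4-iodo-3-methylbutanoate | COC(=O)C[C@H](C)CI | intermediate
18 | [(S)-4-methoxy-2-methyl-4-oxobutyl]zinc iodide | COC(=O)C[C@H](C)C[Zn]I | intermediate
19 | methyl (3R,6Z)-10-[5-(furan-3-ylmethyl)furan-3-yl]-3,7-dimethyldec-6-enoate | COC(=O)C[C@H](C)CC/C=C(/C)CCCc1coc(Cc2ccoc2)c1 | target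

**Step count.** Total: 8 steps. Longest linear sequence: 6 steps (1, 2, 3, 5, 6, 8).

**Steps most likely to fail**

Step 8. Alkyl transfer from the alkylzinc iodide to cobalt may be slow, or the allyl unit may equilibrate through a π-allyl species, giving Z→E isomerisation or attack at C7; the allylic chloride may also ionise and decompose before coupling. The fallback sets out from 14 and moves the stereocentre to catalyst control. The dianion of methyl acetoacetate (NaH, then n-BuLi, THF, 0 °C) is alkylated at its γ-carbon by 14 to give methyl (Z)-10-[5-(furan-3-ylmethyl)furan-3-yl]-7-methyl-3-oxodec-6-enoate F1. Enolisation and O-phosphorylation (NaH, ClP(O)(OEt)2, Et2O, 0 °C) should give the Z-enol phosphate, methyl (2Z,6Z)-3-[(diethoxyphosphoryl)oxy]-10-[5-(furan-3-ylmethyl)furan-3-yl]-7-methyldeca-2,6-dienoate F2. Substitution with Me2CuLi (Et2O, −78 °C) with retention should give methyl (2E,6Z)-10-[5-(furan-3-ylmethyl)furan-3-yl]-3,7-dimethyldeca-2,6-dienoate F3. Asymmetric copper hydride conjugate reduction of the enoate (Cu(OAc)2, DTBM-SEGPHOS, PMHS, t-BuOH, toluene, 0 °C; the ligand antipode that gives 3R to be fixed in a trial run) leaves the isolated C6=C7 alkene and the furans untouched and comes back to the route at 19.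

Step 2. The furfuryl-type cation may alkylate a furan ring (oligomerisation) or open the ring faster than it captures hydride. The fallback sets out from 4 and avoids cations altogether. Oxidation with MnO2 (CH2Cl2, rt) gives (4-bromofuran-2-yl)(furan-3-yl)methanone F4. Wolff–Kishner reduction (N2H4·H2O, KOH, diethylene glycol, 120 → 180 °C) through the hydrazone of F4, [(4-bromofuran-2-yl)(furan-3-yl)methylidene]hydrazine F5, returns to the route at 5.

Step 7. The radical chain may stall, the half-ester may scramble acid and ester through the cyclic anhydride under hot acidic conditions (eroding enantiopurity), or the γ-iodo ester may lactonise on prolonged heating. The fallback sets out from 15 and runs the decarboxylation at room temperature by a thiohydroxamate chain (Barton decarboxylation). Coupling of 15 with N-hydroxypyridine-2-thione (DCC, cat. DMAP, CH2Cl2, 0 °C, dark) gives the O-acyl thiohydroxamate, 2-thioxopyridin-1(2H)-yl methyl (S)-3-methylpentanedioate F6. Visible-light photolysis of F6 in the presence of iodoform (benzene, rt) returns to the route at 17.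

**Further compounds**
F1 | step 8 | methyl (Z)-10-[5-(furan-3-ylmethyl)furan-3-yl]-7-methyl-3-oxodec-6-enoate | COC(=O)CC(=O)CC/C=C(/C)CCCc1coc(Cc2ccoc2)c1
F2 | step 8 | methyl (2Z,6Z)-3-[(diethoxyphosphoryl)oxy]-10-[5-(furan-3-ylmethyl)furan-3-yl]-7-methyldeca-2,6-dienoate | COC(=O)/C=C(\OP(=O)(OCC)OCC)CC/C=C(/C)CCCc1coc(Cc2ccoc2)c1
F3 | step 8 | methyl (2E,6Z)-10-[5-(furan-3-ylmethyl)furan-3-yl]-3,7-dimethyldeca-2,6-dienoate | COC(=O)/C=C(\C)CC/C=C(/C)CCCc1coc(Cc2ccoc2)c1
F4 | step 2 | (4-bromofuran-2-yl)(furan-3-yl)methanone | O=C(c1ccoc1)c1cc(Br)co1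
F5 | step 2 | [(4-bromofuran-2-yl)(furan-3-yl)methylidene]hydrazine | NN=C(c1ccoc1)c1cc(Br)co1
F6 | step 7 | 2-thioxopyridin-1(2H)-yl methyl (S)-3-methylpentanedioate | COC(=O)C[C@H](C)CC(=O)On1ccccc1=S
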